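Measure each flask by its shortfall, the share of the charged Z that does not stand as J. Z opens to J + L and can close again, while Z + J pairs off into Q.

| flask | Z | temperature | remark | time |
|---|---|---|---|---|
| teal | 10 mM | 65 °C | run made earlier |  |
| amber | 40 mM | 80 °C | run made earlier |  |
| Thursday's | 20 mM |  | at 70 °C until 12 h, from then on at 90 °C | 25 h |
| Tuesday's | 20 mM |  | at 90 °C throughout | 40 h |

| run | time / h | J / % |
|---|---|---|
| teal | 2.00 | 55 |
| teal | 3.00 | 75 |
| teal | 5.00 | 87 |
| teal | 8.00 | 95 |
| teal | 10.0 | 95 |
| teal | 15.0 | 94 |
| teal | 25.0 | 94 |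
| amber | 0.833 | 77 |
| amber | 2.50 | 84 |
| amber | 5.00 | 80 |
| amber | 6.00 | 85 |
| amber | 10.0 | 80 |
| amber | 12.0 | 78 |
| amber | 15.0 | 74 |

(readings scatter by 2 percentage points)

- which one finishes higher in amount of J, in percent of the Z charged ("neither" within 2 percentage points) (Thursday's / Tuesday's / neither)
- amount of J at the end, in percent of the Z charged, Thursday's
- amount of J at the end, in percent of the Z charged, Tuesday's

- a species is counted by the Z in it: one Q counts as two
- the earlier runs were read with a standard deviation of 2 percentage points
- on the list of suspects stand: Z + J -> Q; Z <-> J + L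

1. Two versions solve in the head. With no pairing the shortfall is the part of Z that stays closed in its balance with J + L, and with each new J pairing off a Z it is the whole charge. The teal run peaks at a shortfall of 5.00% and the amber run at 16.0%, so both lie near the first version.

2. During the rise, pairing races the first-order opening of Z, so I take the share lost to grow with the charge, as a selectivity factor does. The readings give 0.00500 mM⁻¹ for teal and 0.00400 mM⁻¹ for amber. Their mean gives a shortfall of 9.00% at 20 mM.

3. After its peak the amber run falls. I carry this drain, the share of the charge lost per hour after the peak, 0.00800 h⁻¹, as a reading. With cZ held near its balance with cJ·cL, the pairing rate goes as the cube of the charge, so the share lost goes as its square. I assume a factor 2 per 10 K, which gives 0.00400 h⁻¹ at 90 °C and 1.00 × 10⁻³ h⁻¹ at 70 °C.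

4. Tuesday's flask comes to 75.0%. Thursday's flask comes to 84.6%, higher by 9.6 percentage points.

5. The forecast, which notes “The activation energy is not measured”, also picks Thursday's, but its 82% (77% to 87%) and 71% (63% to 78%) lie below my figures.

6. The flasks give 83.5% for Thursday's and 75.3% for Tuesday's, so Thursday's finishes ahead.

    Z + J → Q (k = 2.67 L mol⁻¹ h⁻¹, Ea = 67.0 kJ mol⁻¹)
    Z ⇌ J + L (K = 0.842 M, k = 0.766 h⁻¹, Ea = 97.0 kJ mol⁻¹, ΔH = 8.00 kJ mol⁻¹)
    (constants at 70 °C)

Take the neighbouring flask, Tuesday's with 8.0 mM of Z. The rise costs 3.60%, and the drain, scaled by the square of the charge, costs 2.56% over 40 h. That leaves 93.8% as J. The flask gives 93.4%, with Q at 5.91%.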